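The 27-membered lactone ring (ring A: C1–C26 plus the ring oxygen) is cut at C2–C3. The feature exploited is that C2, next to the C1 carbonyl, is the only ring carbon that can carry a stabilised carbanion, while all other ring carbons are plain methylenes. C2 is therefore brought in as a phosphonoacetate on the C26 oxygen and C3 as an aldehyde at the far end of the unbranched C3–C26 chain. One intramolecular Horner–Wadsworth–Emmons reaction forms C2=C3 and closes ring A with the ester already in place. The precursor, 24-oxotetracosyl diethylphosphonoacetate, is reached without protecting groups by ozonolysis of a terminal alkene; hydrogenation completes the route.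

Key step: step 4

Remark: 11-bromoundec-1-ene and 14-bromotetradecan-1-ol are taken as catalogue chemicals. Ring carbons are numbered C1 (carbonyl) to C26 (OCH2), so ring A holds 26 carbons and one oxygen, and the C3–C26 chain of the precursor holds 24 carbons.

Step 1
Reactants: 1 11-bromoundec-1-ene; 2 14-bromotetradecan-1-ol
Product: 5 pentacos-24-en-1-ol, via undec-10-enylmagnesium bromide 3 (not isolated), via bromomagnesium 14-bromotetradecan-1-olate 4 (not isolated)
Conditions: 1 (2.4 equiv), Mg, THF, rt → 40 °C; add 2 in THF, 0 °C; Li2CuCl4 (cat.), THF, −10 °C → rt; aq. NH4Cl
Reagents that add atoms: none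
Why: Kochi-type copper-catalysed cross-coupling of a primary alkyl Grignard reagent with a primary alkyl bromide is reliable for long unbranched chains; one equivalent of 3 is spent to turn the hydroxyl of 2 into the unreactive alkoxide 4, the remote terminal alkene is inert, and the hydrocarbon by-products separate easily from the polar alcohol.

Step 2
Reactants: 5 pentacos-24-en-1-ol; 6 2-(diethoxyphosphoryl)acetic acid
Product: 7 pentacos-24-en-1-yl 2-(diethoxyphosphoryl)acetate
Conditions: EDC·HCl, DMAP (cat.), CH2Cl2, 0 °C → rt
Reagents that add atoms: none
Why: Steglich esterification (carbodiimide activation with DMAP acyl transfer) should acylate the unhindered primary alcohol under near-neutral conditions that leave the terminal alkene and the phosphonate untouched, and the urea by-product is removed by aqueous washing.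

Step 3
Reactants: 7 pentacos-24-en-1-yl 2-(diethoxyphosphoryl)acetate
Product: 9 24-oxotetracosyl 2-(diethoxyphosphoryl)acetate, via secondary ozonide 8 (not isolated)
Conditions: O3, CH2Cl2, −40 °C; then PPh3, −40 °C → rt; short silica plug, used at once
Reagents that add atoms: ozone, [O-][O+]=O
Why: Ozonolysis with reductive work-up (1,3-dipolar cycloaddition, Criegee rearrangement to ozonide 8, deoxygenation by PPh3) should cleave the only C=C bond and excise the terminal carbon, leaving the C3 aldehyde without touching the ester or the phosphonate.

Step 4
Reactants: 9 24-oxotetracosyl 2-(diethoxyphosphoryl)acetate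
Product: 10 (E)-hexacos-2-en-26-olide [(3E)-oxacycloheptacos-3-en-2-one]
Conditions: LiCl, DBU, MeCN, rt; 9 in THF added by syringe pump (final ca. 1 mM)
Reagents that add atoms: none
Why: This is an intramolecular Horner–Wadsworth–Emmons olefination under Masamune–Roush conditions: lithium chelation between the phosphoryl and ester carbonyl oxygens acidifies the C2 methylene so that DBU can deprotonate it, the stabilised carbanion adds to the C3 aldehyde, and the oxaphosphetane collapses irreversibly to the C2=C3 enoate and diethyl phosphate. The closest known reaction type is the macrocyclic phosphonoacetate–aldehyde ring closure used for large unsaturated lactones. Ring A closes end to end by a formally 27-exo-trig attack of C2 on the aldehyde carbon, and because the O–C1 ester bond is already present no separate lactonisation is needed. No stereocentre is created, and the E geometry expected from the stabilised phosphonate is of no consequence since the alkene is hydrogenated in step 5. The selectivity that matters is cyclisation over intermolecular olefination, which slow addition of 9 into a large volume of the base solution should secure and which the strain-free, unbranched tether favours at this ring size. The conditions are too mild to cleave the ester or to cause significant aldol condensation of the aldehyde, which never accumulates.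

Step 5
Reactants: 10 (E)-hexacos-2-en-26-olide
Product: 11 26-hexacosanolide (oxacycloheptacosan-2-one)
Conditions: H2 (1 atm), 10% Pd/C, EtOAc, rt
Reagents that add atoms: none
Why: Heterogeneous catalytic hydrogenation should saturate the conjugated C2=C3 double bond, the only reducible group present, while the lactone is inert and no stereocentre is involved.

Compound list
1 | 11-bromoundec-1-ene | C=CCCCCCCCCCBr | starting material
2 | 14-bromotetradecan-1-ol | OCCCCCCCCCCCCCCBr | starting material
3 | undec-10-enylmagnesium bromide | C=CCCCCCCCCC[Mg]Br | intermediate (not isolated)
4 | bromomagnesium 14-bromotetradecan-1-olate | Br[Mg]OCCCCCCCCCCCCCCBr | intermediate (not isolated)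
5 | pentacos-24-en-1-ol | C=CCCCCCCCCCCCCCCCCCCCCCCCO | intermediate
6 | 2-(diethoxyphosphoryl)acetic acid (diethylphosphonoacetic acid) | CCOP(=O)(OCC)CC(=O)O | starting material
7 | pentacos-24-en-1-yl 2-(diethoxyphosphoryl)acetate | CCOP(=O)(OCC)CC(=O)OCCCCCCCCCCCCCCCCCCCCCCCC=C | intermediate
8 | 23-(1,2,4-trioxolan-3-yl)tricosyl 2-(diethoxyphosphoryl)acetate (secondary ozonide, racemic) | CCOP(=O)(OCC)CC(=O)OCCCCCCCCCCCCCCCCCCCCCCCC1OCOO1 | intermediate (not isolated)
9 | 24-oxotetracosyl 2-(diethoxyphosphoryl)acetate | CCOP(=O)(OCC)CC(=O)OCCCCCCCCCCCCCCCCCCCCCCCC=O | intermediate
10 | (E)-hexacos-2-en-26-olide [(3E)-oxacycloheptacos-3-en-2-one] | O=C1/C=C/CCCCCCCCCCCCCCCCCCCCCCCO1 | intermediate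
11 | 26-hexacosanolide (oxacycloheptacosan-2-one) | O=C1CCCCCCCCCCCCCCCCCCCCCCCCCO1 | target

Total step count: 5
Longest linear sequence: 5 steps (steps 1 to 5)

Steps most likely to fail

Step 4. Intermolecular olefination could outrun ring closure and give head-to-tail oligomers, or the aldehyde terminus could undergo base-mediated aldol self-condensation during the slow addition. The fallback closes the same C2=C3 bond by ring-closing metathesis. It sets out from alcohol 5, which would be acylated with acryloyl chloride (Et3N, CH2Cl2, 0 °C) to give pentacos-24-en-1-yl prop-2-enoate F1. Metathesis of F1 with the second-generation Grubbs catalyst RuCl2(=CHPh)(H2IMes)(PCy3) in dilute refluxing CH2Cl2, with loss of ethene, should give enoate 10, where the route is rejoined before step 5.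

Step 1. The magnesium alkoxide 4 could precipitate and stall the cross-coupling, while Wurtz-type homocoupling consumes the Grignard reagent. The fallback masks the hydroxyl before coupling. It sets out from 2, which with 3,4-dihydro-2H-pyran and PPTS in CH2Cl2 should give 2-[(14-bromotetradecyl)oxy]oxane F2. Coupling of F2 with a slight excess of Grignard reagent 3 under Li2CuCl4 catalysis in THF should give 2-(pentacos-24-en-1-yloxy)oxane F3. Acid methanolysis (TsOH, MeOH/THF, rt) should then return alcohol 5, where the route is rejoined.

Step 3. Over-oxidation of the aldehyde to the carboxylic acid, incomplete reduction of peroxidic intermediates, or poor solubility of the long-chain substrate at low temperature could erode the aldehyde. The fallback cleaves the alkene through an isolable glycol and avoids peroxides. It sets out from 7, which on dihydroxylation (OsO4 cat., NMO, acetone/water, rt) should give 24,25-dihydroxypentacosyl 2-(diethoxyphosphoryl)acetate F4 as a purifiable racemic diol. Glycol cleavage of F4 with NaIO4 in THF/water should deliver aldehyde 9, where the route is rejoined.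

Further compounds
F1 | step 4 | pentacos-24-en-1-yl prop-2-enoate | C=CC(=O)OCCCCCCCCCCCCCCCCCCCCCCCC=C
F2 | step 1 | 2-[(14-bromotetradecyl)oxy]oxane (racemic) | BrCCCCCCCCCCCCCCOC1CCCCO1
F3 | step 1 | 2-(pentacos-24-en-1-yloxy)oxane (racemic) | C=CCCCCCCCCCCCCCCCCCCCCCCCOC1CCCCO1
F4 | step 3 | 24,25-dihydroxypentacosyl 2-(diethoxyphosphoryl)acetate (racemic) | CCOP(=O)(OCC)CC(=O)OCCCCCCCCCCCCCCCCCCCCCCCC(O)CO
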